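If I want to know which recipe gives the most ring, I first turn the constants into times at the charged amounts.

all flasks: time 2.5 h

| flask | starting material | activator | remark |
|---|---|---|---|
| amber | 13 mM | 1.20 equiv (fed, over 1.5 h) | all else is in the flask from the start; the feed brings no volume worth counting |
| violet | 13 mM (fed, over 1.5 h) | 1.20 equiv | all else is in the flask from the start; the feed brings no volume worth counting |
| teal | 13 mM | 1.20 equiv | everything together at the start |

    ring ⇌ isomer of the product (K1 = 0.13, k1 = 1.7 × 10⁻⁴ s⁻¹)
    starting material ⇌ dormant form (K2 = 2.1, k2 = 5.2 × 10⁻⁴ s⁻¹)
    starting material + activator → activated form (k3 = 0.016 L mol⁻¹ s⁻¹)
    activated form → ring (k4 = 0.0054 s⁻¹)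
    starting material + activated form → open dimer (k5 = 0.20 L mol⁻¹ s⁻¹)
    starting material → decomposition product (k6 = 4.4 × 10⁻⁷ s⁻¹)

* the flask that comes out highest in amount of ring, in percent of the starting material charged, or "all alike" when all lie within 1.5 percentage points (amber / violet / teal / all alike)
* ring at the end, in percent of the starting material charged, amber
* ring at the end, in percent of the starting material charged, violet
* ring at the end, in percent of the starting material charged, teal

- in percentages every species weighs as the starting material in it: one open dimer counts as two
- run time (amber): 2.5 h

Starting material and dormant form exchange with a relaxation half-life of 0.251 h, much shorter than the run of 2.5 h, so I treat the two as one pool with a third of it free. Multiplying that free share by [activator] and the activation constant gives 0.290 h⁻¹, which I call the pool rate constant. By this way teal's pool loses 51.6% in the run. A second way counts dormant form as lost, and activation then takes 32.4%. The two part, and the second cheats, because dormant form returns well within the run.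

Each activated form that turns to open dimer takes a second starting material. With free [starting material] at its charged share, dimer formation runs at 0.155 of ring closure, so 76.3% of the pool's loss reaches ring or isomer. Ring holds 88.5% of that pair, which gives 34.8% for teal. In amber the activator arrives evenly, so the pool effectively sees it for 1.75 h, and I reckon 26.9%. In violet each portion of the feed has its own shorter time, and the pool loses 39.3%. Taking free [starting material] at 0.5 of teal's figure, I reckon 30.1%. My reckoning puts teal ahead.

The forecast names teal, with 24.5% for amber, 32% for violet and 33% for teal. On amber it says: “Feeding the activator lets the starting material go dormant before it can be activated”.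

The simulation gives 25.1% for amber, 31.3% for violet and 34.0% for teal, so teal comes out highest. The forecast's call would be wrong if a run put violet or amber above teal, or brought all three flasks within 1.5 percentage points; teal stands 2.7 points above violet and 8.9 points above amber. Teal's pool lost 52.1%, against my 51.6%. For teal with 3.00 equiv of activator, the pool rate constant becomes 0.725 h⁻¹, the pool loses 83.7%, and I reckon 56.5% ring. That flask gives 54.4% ring.

All constants are those of an exercise.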